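## Analysis of the target

The target 15, 3,4-dibromo-2-(5-bromo-2-hydroxyphenoxy)phenol, is a diaryl ether of two benzene rings. Ring A is a phenol (C1–OH) with the ether oxygen at C2 and bromine at C4; ring B is a phenol (C1'–OH) with the ether oxygen at C2' and bromines at C3' and C4'. There is no stereocentre, so the problem is only one of placing five heteroatom substituents correctly around the ether bridge. The free ortho-aryloxyphenols are prone to oxidation and over-halogenation and are best kept masked to the end, and the three aryl bromides exclude reductive steps and restrict organometallic chemistry to conditions without bromine–metal exchange. Two things make the synthesis hard. The ether joins two ortho-oxygenated carbons, and C2' is flanked on both sides, so a late etherification would be hindered. In addition, C3'–Br is meta to the ring B hydroxyl, where electrophilic bromination of a phenol or anisole will not put it, whereas C4–Br and C4'–Br are para to their hydroxyls. The route rests on ring B: C2' (ether oxygen) and C1' (hydroxyl) are adjacent and C4' (bromine) is para to C1', the pattern formed when the C=C bond of the aryloxy ketene acetal 5 adds across C3 and C6 of 5-bromo-2-pyrone 7 and the adduct aromatises. The remaining C3'–H then lies between the ether oxygen and the C4' bromine and is the most acidic hydrogen in the molecule, which gives access to the one bromine that electrophilic chemistry cannot deliver.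

## Retrosynthetic reasoning

15 to 13. The two phenolic O–H bonds are traced back to O–CH3 bonds in the dimethyl ether 13. Methyl ethers are chosen because they are inert to amide bases, aryllithiums and electrophilic bromine, and because both can be cleaved in one Lewis-acid operation. The forward reaction has to break two alkyl–oxygen bonds and leave the aryl–oxygen bonds of the bridge and the three C–Br bonds intact.

13 to 12. The C4–Br bond of ring A is cut. In 12 this carbon is para to the ring A methoxy group and is the most nucleophilic position of the molecule, because ring B already carries two bromines and its own para position is occupied. An electrophilic bromination should therefore find it. It is placed after the metalation step so that ring A has no bromine, and hence no second acidic C–H between oxygen and bromine, while the aryllithium is made.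

12 to 10, through 11. The C3'–Br bond is cut. This carbon is meta to the ring B methoxy group and is not reached by electrophilic substitution. In 10 its hydrogen is the only one flanked by an oxygen and a bromine, so deprotonation by a hindered lithium amide should give the aryllithium 11 at this carbon alone, and an electrophilic bromine donor completes the bond. The gain is that the awkward bromine is placed by acidity, with the C4' bromine acting as the directing group.

10 to 5 and 7, through 8 and 9. Two C–C bonds of ring B are cut, C2'–C3' and C1'–C6'. This divides the ring into a four-carbon piece, the diene of pyrone 7 with the C4' bromine already on it, and a two-carbon piece, the C=C bond of ketene acetal 5, which carries the ether oxygen with ring A attached and the future C1' oxygen. The cut is made here and not at the diaryl ether bond because the ether oxygen can then be introduced much earlier on an unhindered primary carbon. The forward reaction has to add 5 to 7 with one orientation, giving the bridged lactone 8. It then has to decarboxylate by a retro-(4+2) reaction to the diene 9 and lose the silyloxy group with the neighbouring hydrogen, so that the methoxy group remains on C1'.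

5 to 3 to 1 and 2; 7 to 6. The O–Si bond of 5 is cut to give ester 3, whose enolate 4 is silylated on oxygen. The alkyl C–O bond of 3 is cut to give guaiacol 1 and methyl bromoacetate 2, a simple phenol alkylation. Pyrone 7 is traced to coumalic acid 6 by exchanging the C5 carboxyl group for bromine, which uses the nucleophilic character of C5 in the ring enol ether.

## Alternatives that were turned down

Alternative 1: Ring A would be built in place of ring B. Its bonds C2–C3 and C5–C6 are cut to give the aryloxyacetone A2 and 2-bromomalonaldehyde A3. In the forward direction a base would condense the two alpha carbons of A2 with the two formyl groups of A3 in a (3+3) benzannulation to give the phenol A1, one demethylation from 15. In its favour, C4–Br and the free C1–OH arrive together and without any selectivity question, and the ether oxygen is introduced by alkylating a phenol with an alpha-halo ketone. On the placing of the ring A bromine it is stronger than the chosen route, which relies on a directing effect. Against it, A2 already contains ring B with both bromines, so the C3'–Br problem is only moved into an earlier building block. The annulation is also on firm ground only for malonaldehydes whose central carbon bears a strongly acidifying group. A3 is an alpha-bromo dialdehyde that the enolate of A2 can attack at bromine or at the C–Br carbon, and it self-condenses in base. The chosen route solves C3'–Br within the route and has a ring-forming step with closer precedent. It answers the ring A question with the strongest available para director and an independent fallback.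

Alternative 2: The aryl C–O bonds at C1 and C1' are traced back to aryl–CHO bonds. The dialdehyde A5 would come from a nucleophilic aromatic substitution between a fluorobenzaldehyde and a salicylaldehyde. In the forward key step a peracid would convert both formyl groups of A5 into formates by aryl migration, giving the bis-formate A4, which hydrolyses to 15. This is the shortest plan on paper: it is convergent, needs no protecting groups, and fixes all three bromines in the building blocks. On step economy and on certainty of the bromine positions it is stronger than the chosen route. Against it, the ring B building block with contiguous formyl, leaving group and two bromines is not a commodity chemical and itself needs a directed metalation, so part of the length is hidden. The substitution joins a deactivated ortho-formyl phenoxide to a crowded fluoride. The oxidation must prefer aryl over hydride migration twice in one molecule, on rings that each carry a bromine para to the formyl carbon. Only the ortho aryloxy donor helps, and a single hydride migration ends in a carboxylic acid that cannot be rescued. The chosen route offers instead cheap starting materials, an endgame of routine reactions, and no dependence on two migratory aptitudes.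

Alternative 3: Ring A would be made from the 3-aryloxy-4-pyranone A7. The carbanion of nitromethane A8 adds to C2 of the pyranone, the ring opens, and it recloses on carbon to give the nitrophenol A6. In its favour, the pyranone-to-nitrophenol conversion is an established ring transformation, the nitro group ends para to the hydroxyl without ambiguity, and the hydroxyl is free. On precedent for the ring transformation it is about equal to the chosen route. Against it, nitrogen must then be exchanged for bromine by reduction in the presence of two aryl bromides, diazotisation and Sandmeyer bromination, before the demethylation. A7 also requires the hindered ring B oxygen to be attached to C3 of a pyranone, for which neither partner is a good substrate, and ring B must again be fully brominated beforehand. The chosen route uses the same idea of turning a six-membered oxygen heterocycle into a benzene ring, but its heterocycle carries the bromine itself, so no functional group exchange follows. Its ether oxygen is introduced on a primary alkyl bromide.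

Key step: step 4

Remark on the chemistry: in step 4 the decarboxylation is assumed to precede loss of the silanol; the opposite order would lead to the same product 10. Compounds 8 and 9 are expected as mixtures of stereoisomers whose configuration is erased in the same step, so they are drawn without stereodescriptors.

## Route

Step 1
Reactants: 1 guaiacol (2-methoxyphenol); 2 methyl bromoacetate
Product: 3 methyl 2-(2-methoxyphenoxy)acetate
Conditions: K2CO3, acetone, reflux
Reagents that add atoms: none
Why: Williamson ether synthesis; the phenoxide formed by K2CO3 displaces bromide from the primary, carbonyl-activated carbon by SN2, and O-alkylation is the only significant pathway in acetone.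

Step 2
Reactants: 3 methyl 2-(2-methoxyphenoxy)acetate
Product: 5 (Z)-1-methoxy-2-(2-methoxyphenoxy)-1-(trimethylsilyloxy)ethene, via lithium ester enolate 4 (not isolated)
Conditions: LiN(iPr)2 (LDA), THF, −78 °C; then Me3SiCl, −78 °C to rt; non-aqueous work-up
Reagents that add atoms: chlorotrimethylsilane, C[Si](C)(C)Cl
Why: Ester enolate formation and O-silylation to a ketene silyl acetal; the alpha CH2 is far more acidic than any aryl C–H, and at −78 °C self-condensation should be slow. Chelation of lithium between the enolate oxygen and the aryloxy oxygen should place O–Li, and then O–Si, cis to the aryloxy group (the Z acetal), although the geometry has no bearing on step 4.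

Step 3
Reactants: 6 coumalic acid (2-oxo-2H-pyran-5-carboxylic acid)
Product: 7 5-bromo-2H-pyran-2-one
Conditions: NBS (1 equiv), LiOAc (cat.), MeCN–H2O, rt
Reagents that add atoms: N-bromosuccinimide, O=C1CCC(=O)N1Br
Why: Hunsdiecker-type ipso-bromodecarboxylation, known for pyrone carboxylic acids; C5 is the nucleophilic beta carbon of the ring enol ether O1–C6=C5, so electrophilic bromine adds there and loss of CO2 restores the pyrone. Limiting NBS to one equivalent should hold back a second bromination at C3.

Step 4
Reactants: 5 (Z)-1-methoxy-2-(2-methoxyphenoxy)-1-(trimethylsilyloxy)ethene; 7 5-bromo-2H-pyran-2-one
Product: 10 4-bromo-1-methoxy-2-(2-methoxyphenoxy)benzene, via bridged bicyclic lactone 8 (not isolated), via methoxy silyloxy cyclohexadiene 9 (not isolated)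
Conditions: 5 (2 equiv), iPr2NEt (cat.), PhMe, 120 °C, sealed tube; then DBU, 60 °C
Reagents that add atoms: none
Why: This is an inverse-electron-demand Diels–Alder addition of the electron-rich acetal 5 to the diene C3=C4–C5=C6 of pyrone 7, the known reaction of 2-pyrones (3-bromo- and 5-bromo-2-pyrone included) with ketene acetals and enol ethers, which ends in loss of CO2 and of an alcohol to give an aryl ether. Bond formation should be asynchronous: the CH(OAr) carbon of 5 has the larger HOMO coefficient, because the two oxygen donors on the acetal carbon outweigh the single aryloxy donor, and it bonds first to pyrone C6, the delta carbon of the dienoate and its most electrophilic terminus; the acetal carbon then closes onto C3. Ring B is thus closed as a six-membered carbocycle by an intermolecular (4+2) cycloaddition that forms both new C–C bonds (C2'–C3' and C1'–C6') and gives lactone 8. At 120 °C 8 should lose CO2 by a retro-(4+2) reaction to give diene 9, and DBU then removes the hydrogen on the aryloxy-bearing carbon as trimethylsilanolate departs; this is the better leaving group of the mixed acetal, so the methoxy group stays on the ring. The four stereocentres of 8 and the two of 9 are all erased on aromatisation, so the endo/exo ratio and the acetal geometry do not matter and no stereocontrol is needed. The selectivity the step does need is regiochemical, and the polarity match described places the pyrone C5 bromine para to the methoxy carbon and meta to the aryloxy carbon, as in 10. The catalytic iPr2NEt keeps the medium free of acid, which would favour ionisation of the acetal with loss of methanol.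

Step 5
Reactants: 10 4-bromo-1-methoxy-2-(2-methoxyphenoxy)benzene
Product: 12 1,2-dibromo-4-methoxy-3-(2-methoxyphenoxy)benzene, via aryllithium 11 (not isolated)
Conditions: LiN(iPr)2 (LDA), THF, −78 °C; then BrCl2C–CCl2Br, −78 °C
Reagents that add atoms: 1,2-dibromo-1,1,2,2-tetrachloroethane, ClC(Cl)(Br)C(Cl)(Cl)Br
Why: Directed ortho-metalation followed by electrophilic bromination; the C3'–H between the aryloxy oxygen and bromine is acidified by two adjacent inductive groups, as in the known lithiation of 3-bromoanisole between its substituents. The amide base does not undergo bromine–lithium exchange, and at −78 °C the ortho-bromoaryllithium 11 should not lose LiBr before the bromine donor transfers Br+ and leaves as tetrachloroethene.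

Step 6
Reactants: 12 1,2-dibromo-4-methoxy-3-(2-methoxyphenoxy)benzene
Product: 13 1,2-dibromo-3-(5-bromo-2-methoxyphenoxy)-4-methoxybenzene
Conditions: NBS (1 equiv), MeCN, 0 °C to rt
Reagents that add atoms: N-bromosuccinimide, O=C1CCC(=O)N1Br
Why: Electrophilic aromatic bromination; ring A is the only ring without a deactivating halogen, and its methoxy group is a stronger para director than the bridging oxygen, whose lone pair is shared with the electron-poor and twisted dibromo ring. Ring B is deactivated and its position para to methoxy is already occupied.

Step 7
Reactants: 13 1,2-dibromo-3-(5-bromo-2-methoxyphenoxy)-4-methoxybenzene
Product: 15 3,4-dibromo-2-(5-bromo-2-hydroxyphenoxy)phenol, via bis(dibromoboryl) ether 14 (not isolated)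
Conditions: BBr3 (excess), CH2Cl2, −78 °C to rt; then H2O
Reagents that add atoms: none
Why: Lewis-acid cleavage of aryl methyl ethers; boron coordinates each methoxy oxygen and bromide attacks the methyl carbon by SN2, which cannot happen at the sp2 carbons of the diaryl ether. Hydrolysis of the aryloxyborane 14 releases both phenols, and the C–Br bonds are inert to the reagent.

## Compound list

1 | guaiacol (2-methoxyphenol) | COc1ccccc1O | starting material
2 | methyl bromoacetate | COC(=O)CBr | starting material
3 | methyl 2-(2-methoxyphenoxy)acetate | COC(=O)COc1ccccc1OC | intermediate
4 | lithium (E)-1-methoxy-2-(2-methoxyphenoxy)ethen-1-olate (O–Li cis to the aryloxy group) | CO/C(O[Li])=C/Oc1ccccc1OC | intermediate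
5 | (Z)-1-methoxy-2-(2-methoxyphenoxy)-1-(trimethylsilyloxy)ethene | CO/C(O[Si](C)(C)C)=C/Oc1ccccc1OC | intermediate
6 | coumalic acid (2-oxo-2H-pyran-5-carboxylic acid) | O=C(O)c1ccc(=O)oc1 | starting material
7 | 5-bromo-2H-pyran-2-one | O=c1ccc(Br)co1 | intermediate
8 | 6-bromo-8-methoxy-7-(2-methoxyphenoxy)-8-(trimethylsilyloxy)-2-oxabicyclo[2.2.2]oct-5-en-3-one (mixture of stereoisomers) | O=C1OC2C(Oc3ccccc3OC)C(OC)(O[Si](C)(C)C)C1C=C2Br | intermediate
9 | 2-bromo-5-methoxy-6-(2-methoxyphenoxy)-5-(trimethylsilyloxy)cyclohexa-1,3-diene (mixture of stereoisomers) | COC1(O[Si](C)(C)C)C=CC(Br)=CC1Oc1ccccc1OC | intermediate
10 | 4-bromo-1-methoxy-2-(2-methoxyphenoxy)benzene | COc1ccc(Br)cc1Oc1ccccc1OC | intermediate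
11 | [6-bromo-3-methoxy-2-(2-methoxyphenoxy)phenyl]lithium | COc1ccc(Br)c([Li])c1Oc1ccccc1OC | intermediate
12 | 1,2-dibromo-4-methoxy-3-(2-methoxyphenoxy)benzene | COc1ccc(Br)c(Br)c1Oc1ccccc1OC | intermediate
13 | 1,2-dibromo-3-(5-bromo-2-methoxyphenoxy)-4-methoxybenzene | COc1ccc(Br)cc1Oc1c(OC)ccc(Br)c1Br | intermediate
14 | 1,2-dibromo-3-[5-bromo-2-(dibromoboranyloxy)phenoxy]-4-(dibromoboranyloxy)benzene | BrB(Br)Oc1ccc(Br)cc1Oc1c(OB(Br)Br)ccc(Br)c1Br | intermediate
15 | 3,4-dibromo-2-(5-bromo-2-hydroxyphenoxy)phenol | Oc1ccc(Br)cc1Oc1c(O)ccc(Br)c1Br | target

## Step count and least certain steps

Total step count: 7. Longest linear sequence: 6 steps (steps 1, 2, 4, 5, 6 and 7 from 1); step 3 is a one-step branch.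

Step 4 (key step). Several things may go wrong.
- The cycloaddition may be slow, because 7 is only a moderately electron-poor diene and 5 is a trisubstituted alkene, which leaves time for hydrolysis or thermal decay of the acetal.
- Orientation may be eroded, because the aryloxy donor opposes the polarisation set by the acetal oxygens.
- Conjugate addition at C6 may be followed by opening of the pyrone instead of ring closure.
- Aromatisation may proceed by loss of methanol instead of the silanol, which would unmask the ring B oxygen.

Fallback: the ring construction is given up and the diaryl ether bond is made directly. The fallback sets out from 1, which is coupled with (5-bromo-2-methoxyphenyl)boronic acid (COc1ccc(Br)cc1B(O)O) in a Chan–Lam reaction [Cu(OAc)2, pyridine, 4 Å molecular sieves, CH2Cl2, air, rt]. The C–Br bond is untouched at room temperature, and the route is rejoined at 10. This fallback makes no compound outside the list (F0).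

Step 5. The ortho-bromoaryllithium 11 may decay by loss of LiBr to an aryne if the temperature rises. Bromine migration, or bromine–lithium exchange between 11 and freshly formed 12, may scramble the halogen pattern during the quench. Fallback: the aryllithium is trapped as it forms and the bromine is introduced by ipso substitution. The fallback sets out from 10, which is treated with LiN(iPr)2 in the presence of Me3SiCl at −78 °C (in situ quench) to give [6-bromo-3-methoxy-2-(2-methoxyphenoxy)phenyl]trimethylsilane F1. Br2 (2 equiv, CH2Cl2, 0 °C) should then effect ipso-bromodesilylation on ring B and para bromination of ring A in one operation, and the route is rejoined at 13.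

Step 6. Site selectivity may be lost through bromination para to the bridging oxygen on ring A, or a second bromination may occur, because the difference in directing power between methoxy and aryloxy is real but not large. Fallback: the order of the last two operations is reversed so that a free hydroxyl directs. The fallback sets out from 12, which is demethylated with BBr3 to 3,4-dibromo-2-(2-hydroxyphenoxy)phenol F2. One equivalent of Bu4NBr3 (CH2Cl2–MeOH, rt) should brominate para to the ring A hydroxyl, since the ring B para position is occupied and that ring is deactivated. The route is rejoined at 15.

Step 3. A second bromination at C3 of the pyrone may occur, and the pyrone may be opened hydrolytically in the aqueous medium. Fallback: decarboxylation and bromination are separated. The fallback sets out from 6, which is decarboxylated by flash pyrolysis over copper to 2H-pyran-2-one F3. Photochemical addition of Br2 across C5=C6 (CH2Cl2, −78 °C, hν) should give trans-5,6-dibromo-5,6-dihydro-2H-pyran-2-one F4. Et3N then removes H5 and the C6 bromide, and the route is rejoined at 7.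

## Further compounds

F0 | step 4 | none | none
F1 | step 5 | [6-bromo-3-methoxy-2-(2-methoxyphenoxy)phenyl]trimethylsilane | COc1ccc(Br)c([Si](C)(C)C)c1Oc1ccccc1OC
F2 | step 6 | 3,4-dibromo-2-(2-hydroxyphenoxy)phenol | Oc1ccccc1Oc1c(O)ccc(Br)c1Br
F3 | step 3 | 2H-pyran-2-one | O=c1cccco1
F4 | step 3 | trans-5,6-dibromo-5,6-dihydro-2H-pyran-2-one (racemic, one enantiomer drawn) | O=C1C=C[C@@H](Br)[C@H](Br)O1
A1 | alternative 1 | 4-bromo-2-(2,3-dibromo-6-methoxyphenoxy)phenol | COc1ccc(Br)c(Br)c1Oc1cc(Br)ccc1O
A2 | alternative 1 | 1-(2,3-dibromo-6-methoxyphenoxy)propan-2-one | CC(=O)COc1c(OC)ccc(Br)c1Br
A3 | alternative 1 | 2-bromomalonaldehyde (2-bromopropanedial) | O=CC(Br)C=O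
A4 | alternative 2 | 4-bromo-2-(2,3-dibromo-6-formyloxyphenoxy)phenyl formate | O=COc1ccc(Br)cc1Oc1c(OC=O)ccc(Br)c1Br
A5 | alternative 2 | 4-bromo-2-(2,3-dibromo-6-formylphenoxy)benzaldehyde | O=Cc1ccc(Br)cc1Oc1c(C=O)ccc(Br)c1Br
A6 | alternative 3 | 2-(2,3-dibromo-6-methoxyphenoxy)-4-nitrophenol | COc1ccc(Br)c(Br)c1Oc1cc([N+](=O)[O-])ccc1O
A7 | alternative 3 | 3-(2,3-dibromo-6-methoxyphenoxy)-4H-pyran-4-one | COc1ccc(Br)c(Br)c1Oc1coccc1=O
A8 | alternative 3 | nitromethane | C[N+](=O)[O-]
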